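80.0% of the substrate charged is what these flasks keep as product if the capture agent takes its whole charge out of the partner; the question is whether that toll is paid in full.

| setting | violet | teal | ochre | dusk | autumn | dawn | summer |
|---|---|---|---|---|---|---|---|
| substrate | 0.018 M | 0.072 M | 0.036 M | 0.036 M | 0.036 M | 0.036 M | 0.036 M |
| partner | 1.1 equiv | 1.1 equiv | 1.7 equiv | 1.10 equiv | 1.10 equiv | 1.10 equiv | 1.10 equiv |
| capture agent | 0.0108 M | 0.0108 M | 0.0108 M | 0.0108 M | 0.0108 M | 0.0108 M | 0.0108 M |
| temperature | 50 °C | 80 °C | 50 °C | 55 °C |  | 105 °C | 80 °C |
| remark | run made earlier | run made earlier | run made earlier |  | at 105 °C until 6.0 d, from then on at 55 °C |  |  |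
| time |  |  |  | 20 d | 20 d | 20 d | 20 d |

- violet (time / d: product / %, substrate / %): 1.67: 0, 99.0; 2.50: 0, 98.8; 4.00: 0.1, 96.2; 6.00: 0, 97.4; 8.00: 0, 94.8; 12.0: 0, 93.9; 20.0: 0.6, 88.3
- teal (time / d: product / %, substrate / %): 0.500: 0, 89.7; 0.833: 0.5, 85.4; 1.25: 1.5, 76.5; 1.67: 5.1, 70.7; 2.50: 11.2, 59.5; 4.00: 24.8, 42.2; 6.00: 43.1, 28.0
- ochre (time / d: product / %, substrate / %): 1.67: 0.6, 98.8; 5.00: 0.5, 98.6; 10.0: 0, 94.7; 15.0: 0, 93.8; 20.0: 0.1, 89.7

(each reading ± 1 percentage point)

- on the list of suspects stand: substrate -> open intermediate; partner -> second intermediate; open intermediate + second intermediate -> product; second intermediate + capture agent -> trapped intermediate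

- the flask with the highest amount of product, in percent of the substrate charged ("all alike" if they lie within 1.5 percentage points) (dusk / autumn / dawn / summer / all alike)
- final product, as a percentage of the substrate charged, in dusk
- final product, as a percentage of the substrate charged, in autumn
- final product, as a percentage of the substrate charged, in dawn
- final product, as a percentage of the substrate charged, in summer

The suspects are these: substrate opens to the open intermediate, partner turns into the second intermediate, the two couple to product, and the capture agent takes second intermediate into trapped intermediate. In the teal run at 6.00 d, the readings leave 28.9% of the charge between substrate and product, read here as open intermediate. That is 0.0208 M, more than the capture charge there, so the capture agent has a standing rival for second intermediate.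

The first way to the yield of a finished flask is the balance above, and it needs the capture agent spent to the last. A second way, reckoned here and not the forecast's, supposes a selectivity factor of one. Second intermediate then divides in proportion to its two takers, and since both fall together, the proportion stays that of the charges. This gives the capture share φ, the part of second intermediate lost to the capture agent: 23.1%. Product from the partner charged is then 84.6%. Going round once more, that split takes 0.00914 M of capture agent, less than the charge, so under this split the capture agent is not spent, against what the first way needs. The two ways part by 4.6 percentage points, and the reckoning here commits to 84.6% for a hot flask run to its end.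

The forecast names dawn as the richest flask, with 80% (75% to 84%) there, 79% (73% to 83%) in autumn, 69% (62% to 75%) in summer and 0.5% (0% to 4%) in dusk. Its ceiling is the 80.0% of the first way: “Dawn reaches the ceiling.”

The flasks give 91.1% in dawn, 87.4% in autumn, 73.3% in summer and 1.06% in dusk, so dawn leads, as forecast.

    substrate → open intermediate (k = 1.50 × 10⁻⁴ /min, Ea = 120 kJ/mol)
    partner → second intermediate (k = 3.01 × 10⁻⁴ /min, Ea = 116 kJ/mol)
    open intermediate + second intermediate → product (k = 0.00438 /M/min, Ea = 87.0 kJ/mol)
    second intermediate + capture agent → trapped intermediate (k = 0.00161 /M/min, Ea = 85.0 kJ/mol)
    (constants at 80 °C)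

Dawn stands above both reckonings. The capture step is the main cost: without it, dawn gives 99.6%. Yet dawn ends with 37.9% of its capture agent unused, and its trapped intermediate, 0.00671 M, is 16.9% of the partner charged, below φ. So the first way cheats more than the second. The neighbour with dusk's charges at 80 °C has the same φ, so the reckoned figure there is again 84.6%, a figure that dawn has already shown to run low. After 20.0 d this neighbour holds 73.3%, with 25.4% still open intermediate, and its trapped intermediate, 0.00564 M, is 14.2% of the partner charged, below φ. Summer is the same flask, and at 200 d it holds 89.9%, above the reckoned figure.

Readings and results are calculated on assumed constants; the scatter is artificial.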